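**Strategy.** Drimane numbering is used for the decalin. Ring A is a bare (CH2)3 bridge between the two quaternary carbons C4 and C10, so its C1–C2 edge can be made last by ring-closing metathesis. A ring B cyclohexenone from (R)-carvone carries a vinyl group on C10 and a 2-methylpent-4-en-2-yl arm on C5, trans to each other. The metathesis closes ring A as a trans-fused cyclohexene whose only trace is removed by hydrogenation. Carvone supplies the C5 stereocentre, the C7=C8 olefin with its methyl and the C9 carbonyl, which becomes the C9–C11 unit that is finally coupled with farnesyl bromide.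

Key step: step 5

**Route**

Step 1
Reactants: 1 (R)-(−)-carvone
Product: 2 (5R)-5-(2-bromopropan-2-yl)-2-methylcyclohex-2-en-1-one
Conditions: HBr (33% in AcOH), 0 °C
Reagents that add atoms: hydrogen bromide, Br
Why: Markovnikov ionic hydrobromination, in which protonation of the 1,1-disubstituted isopropenyl group gives a tertiary cation at C4 that bromide captures, while the electron-poor enone olefin and the C5 stereocentre are left alone.

Step 2
Reactants: 2 (5R)-5-(2-bromopropan-2-yl)-2-methylcyclohex-2-en-1-one
Product: 3 (5R)-2-methyl-5-(2-methylpent-4-en-2-yl)cyclohex-2-en-1-one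
Conditions: Bu3SnCH2CH=CH2 (5 equiv), AIBN (cat.), benzene, 80 °C
Reagents that add atoms: allyltributylstannane, C=CC[Sn](CCCC)(CCCC)CCCC
Why: Keck radical allylation, in which bromine abstraction by Bu3Sn• gives the tertiary C4 radical that adds to the allylstannane and expels Bu3Sn•, so the gem-dimethyl quaternary carbon is made without a cationic or basic intermediate that could epimerise C5 or close a cyclopropane.

Step 3
Reactants: 3 (5R)-2-methyl-5-(2-methylpent-4-en-2-yl)cyclohex-2-en-1-one
Product: 5 (5R,6S)-2,6-dimethyl-5-(2-methylpent-4-en-2-yl)cyclohex-2-en-1-one, via lithium enolate 4 (not isolated)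
Conditions: LiN(iPr)2 (LDA), THF, −78 °C; MeI, −78 → 0 °C
Reagents that add atoms: lithium diisopropylamide, [Li]N(C(C)C)C(C)C (lithium in 4 only); iodomethane, CI
Why: Kinetic enolate alkylation, in which LiN(iPr)2 removes a proton from the only sp3 alpha carbon (the future C10) and MeI attacks anti to the C5 substituent; the configuration of this centre does not matter because it is enolised again in step 4.

Step 4
Reactants: 5 (5R,6S)-2,6-dimethyl-5-(2-methylpent-4-en-2-yl)cyclohex-2-en-1-one
Product: 8 (5S,6S)-6-ethenyl-2,6-dimethyl-5-(2-methylpent-4-en-2-yl)cyclohex-2-en-1-one, via lithium enolate 6 (not isolated), via sulfoxide adduct 7 (not isolated)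
Conditions: LiN(iPr)2, THF, −78 → −30 °C; PhS(O)CH=CH2, −78 → 0 °C; NH4Cl aq.; crude adduct, NaHCO3, toluene, 110 °C
Reagents that add atoms: lithium diisopropylamide, [Li]N(C(C)C)C(C)C (lithium in 6 only); phenyl vinyl sulfoxide, C=CS(=O)c1ccccc1
Why: Michael addition of the trisubstituted enolate to phenyl vinyl sulfoxide (a vinyl cation equivalent) and thermal sulfoxide syn-elimination, in which the acceptor approaches the enolate face anti to the bulky C5 tert-alkyl arm, so the vinyl group (C1) ends up trans to the arm and the methyl cis, which sets the C10 quaternary centre.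

Step 5
Reactants: 8 (5S,6S)-6-ethenyl-2,6-dimethyl-5-(2-methylpent-4-en-2-yl)cyclohex-2-en-1-one
Product: 9 (4aS,8aS)-2,5,5,8a-tetramethyl-4a,5,6,8a-tetrahydronaphthalen-1(4H)-one
Conditions: second-generation Grubbs catalyst (H2IMes)(PCy3)Cl2Ru=CHPh (5 mol%), toluene (0.005 M), 80 °C, argon sparge
Reagents that add atoms: none
Why: Ring-closing olefin metathesis: the ruthenium benzylidene exchanges onto the unhindered terminal olefin of the C4 arm, the resulting alkylidene undergoes intramolecular [2+2] cycloaddition with the C10 vinyl group, and cycloreversion of the ruthenacyclobutane releases ethene and forms the C1=C2 bond. The closest known reaction type is the closure of 1,7-dienes to cyclohexenes in which one olefin sits on a quaternary carbon. Ring A is closed as a six-membered ring with the new olefin endocyclic, trans-fused to ring B. No stereocentre is created; the trans ring fusion follows from the trans relation of the C10 vinyl group and the C5 arm fixed in step 4. The step needs chemoselectivity for the two monosubstituted olefins over the trisubstituted, electron-poor C7=C8 olefin, which the substitution pattern provides, and cyclisation over cross-metathesis, which the gauche arrangement of the two equatorial arms, the gem-dimethyl group on C4 and high dilution secure.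

Step 6
Reactants: 9 (4aS,8aS)-2,5,5,8a-tetramethyl-4a,5,6,8a-tetrahydronaphthalen-1(4H)-one
Product: 10 (4aS,8aS)-2,5,5,8a-tetramethyl-4a,5,6,7,8,8a-hexahydronaphthalen-1(4H)-one
Conditions: H2 (1 atm), RhCl(PPh3)3 (10 mol%), benzene–EtOH, rt
Reagents that add atoms: none
Why: Homogeneous hydrogenation with RhCl(PPh3)3 is selective for the cis-disubstituted C1=C2 olefin over the trisubstituted, conjugated C7=C8 olefin, and no stereocentre is affected.

Step 7
Reactants: 10 (4aS,8aS)-2,5,5,8a-tetramethyl-4a,5,6,7,8,8a-hexahydronaphthalen-1(4H)-one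
Product: 11 (4aS,8aS)-2,5,5,8a-tetramethyl-1-methylidene-1,4,4a,5,6,7,8,8a-octahydronaphthalene
Conditions: Cp2TiMe2 (3 equiv), toluene, 70 °C, dark
Reagents that add atoms: dimethyltitanocene, C[Ti](C)(C1C=CC=C1)C1C=CC=C1
Why: Petasis methylenation, in which the non-basic titanium methylidene formed from Cp2TiMe2 converts the hindered, alpha-quaternary enone carbonyl into the exocyclic C9=C11 methylene without enolisation or conjugate addition.

Step 8
Reactants: 11 (4aS,8aS)-2,5,5,8a-tetramethyl-1-methylidene-1,4,4a,5,6,7,8,8a-octahydronaphthalene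
Product: 13 (−)-drimenol, via alkylborane 12 (not isolated)
Conditions: 9-BBN, THF, 0 °C → rt; then NaOH aq., H2O2, 0 °C → rt
Reagents that add atoms: 9-borabicyclo[3.3.1]nonane, B1C2CCCC1CCC2 (boron in 12 only); hydrogen peroxide, OO
Why: Hydroboration–oxidation, in which 9-BBN adds to the 1,1-disubstituted terminus of the diene with boron on C11 and delivers hydrogen to C9 from the alpha face, opposite the axial C10 methyl group, which sets C9 with the CH2OH group beta.

Step 9
Reactants: 13 (−)-drimenol
Product: 14 (1S,4aS,8aS)-1-(bromomethyl)-2,5,5,8a-tetramethyl-1,4,4a,5,6,7,8,8a-octahydronaphthalene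
Conditions: CBr4, PPh3, CH2Cl2, 0 °C → rt
Reagents that add atoms: tetrabromomethane, BrC(Br)(Br)Br
Why: Appel reaction, in which SN2 displacement of the alkoxyphosphonium by bromide at the primary C11 leaves C9 and the C7=C8 olefin untouched.

Step 10
Reactants: 14 (1S,4aS,8aS)-1-(bromomethyl)-2,5,5,8a-tetramethyl-1,4,4a,5,6,7,8,8a-octahydronaphthalene; 15 (2E,6E)-farnesyl bromide
Product: 17 target hydrocarbon CNP0141177.1, via drimenylmagnesium bromide 16 (not isolated)
Conditions: Mg, THF, 50 °C; then 15, Li2CuCl4 (5 mol%), THF, −78 → 0 °C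
Reagents that add atoms: magnesium, [Mg] (magnesium in 16 only)
Why: Kochi-type copper-catalysed coupling of a primary alkyl Grignard reagent with an allylic bromide, in which Li2CuCl4 at low temperature should deliver the alkyl group to the alpha carbon (SN2) of the farnesyl unit with retention of the (2E,6E) geometry, forming the C11–C12 bond.

**Compound list**

1 | (R)-(−)-carvone, (5R)-2-methyl-5-(prop-1-en-2-yl)cyclohex-2-en-1-one | O=C1C(C)=CC[C@@H](C(C)=C)C1 | starting material
2 | (5R)-5-(2-bromopropan-2-yl)-2-methylcyclohex-2-en-1-one | O=C1C(C)=CC[C@@H](C(C)(C)Br)C1 | intermediate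
3 | (5R)-2-methyl-5-(2-methylpent-4-en-2-yl)cyclohex-2-en-1-one | O=C1C(C)=CC[C@@H](C(C)(C)CC=C)C1 | intermediate
4 | lithium (3R)-6-methyl-3-(2-methylpent-4-en-2-yl)cyclohexa-1,5-dien-1-olate (enolate of 3) | [Li]OC1=C[C@H](C(C)(C)CC=C)CC=C1C | intermediate
5 | (5R,6S)-2,6-dimethyl-5-(2-methylpent-4-en-2-yl)cyclohex-2-en-1-one (trans isomer; the C6 epimer is carried along) | O=C1C(C)=CC[C@@H](C(C)(C)CC=C)[C@@H]1C | intermediate
6 | lithium (3S)-2,6-dimethyl-3-(2-methylpent-4-en-2-yl)cyclohexa-1,5-dien-1-olate (enolate of 5) | [Li]OC1=C(C)[C@H](C(C)(C)CC=C)CC=C1C | intermediate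
7 | (5S,6S)-2,6-dimethyl-5-(2-methylpent-4-en-2-yl)-6-[2-(phenylsulfinyl)ethyl]cyclohex-2-en-1-one (both sulfur epimers) | O=C1C(C)=CC[C@@H](C(C)(C)CC=C)[C@@]1(CCS(=O)c1ccccc1)C | intermediate
8 | (5S,6S)-6-ethenyl-2,6-dimethyl-5-(2-methylpent-4-en-2-yl)cyclohex-2-en-1-one | O=C1C(C)=CC[C@@H](C(C)(C)CC=C)[C@@]1(C=C)C | intermediate
9 | (4aS,8aS)-2,5,5,8a-tetramethyl-4a,5,6,8a-tetrahydronaphthalen-1(4H)-one | O=C1C(C)=CC[C@H]2C(C)(C)CC=C[C@]12C | intermediate
10 | (4aS,8aS)-2,5,5,8a-tetramethyl-4a,5,6,7,8,8a-hexahydronaphthalen-1(4H)-one (11-nordrim-7-en-9-one) | O=C1C(C)=CC[C@H]2C(C)(C)CCC[C@]12C | intermediate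
11 | (4aS,8aS)-2,5,5,8a-tetramethyl-1-methylidene-1,4,4a,5,6,7,8,8a-octahydronaphthalene (drima-7,9(11)-diene) | C=C1C(C)=CC[C@H]2C(C)(C)CCC[C@]12C | intermediate
12 | 9-{[(1S,4aS,8aR)-2,5,5,8a-tetramethyl-1,4,4a,5,6,7,8,8a-octahydronaphthalen-1-yl]methyl}-9-borabicyclo[3.3.1]nonane | C(B1C2CCCC1CCC2)[C@H]1C(C)=CC[C@H]2C(C)(C)CCC[C@]12C | intermediate
13 | (−)-drimenol, [(1S,4aS,8aS)-2,5,5,8a-tetramethyl-1,4,4a,5,6,7,8,8a-octahydronaphthalen-1-yl]methanol | OC[C@H]1C(C)=CC[C@H]2C(C)(C)CCC[C@]12C | intermediate
14 | (1S,4aS,8aS)-1-(bromomethyl)-2,5,5,8a-tetramethyl-1,4,4a,5,6,7,8,8a-octahydronaphthalene (drimenyl bromide) | BrC[C@H]1C(C)=CC[C@H]2C(C)(C)CCC[C@]12C | intermediate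
15 | (2E,6E)-farnesyl bromide, (2E,6E)-1-bromo-3,7,11-trimethyldodeca-2,6,10-triene | CC(C)=CCC/C(C)=C/CC/C(C)=C/CBr | starting material
16 | drimenylmagnesium bromide (Grignard reagent of 14) | Br[Mg]C[C@H]1C(C)=CC[C@H]2C(C)(C)CCC[C@]12C | intermediate
17 | CNP0141177.1, (1S,4aS,8aS)-2,5,5,8a-tetramethyl-1-[(3E,7E)-4,8,12-trimethyltrideca-3,7,11-trien-1-yl]-1,4,4a,5,6,7,8,8a-octahydronaphthalene | CC(C)=CCC/C(C)=C/CC/C(C)=C/CC[C@H]1C(C)=CC[C@H]2C(C)(C)CCC[C@]12C | target

**Totals**

Total step count: 10. Longest linear sequence: 10 steps (1 to 17).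

**Steps most likely to fail**

Step 4. The congested tertiary enolate 6 may add too slowly to the vinyl sulfoxide next to the tert-alkyl arm, with proton transfer winning over C–C bond formation. The fallback sets out from 5 and comes back at 8. Enolate 6 is trapped at −78 °C with monomeric formaldehyde (cracked paraformaldehyde), a small and very reactive electrophile that should approach anti to the arm in the same way, to give (5S,6R)-6-(hydroxymethyl)-2,6-dimethyl-5-(2-methylpent-4-en-2-yl)cyclohex-2-en-1-one F1. Dess–Martin oxidation (NaHCO3, CH2Cl2) gives the keto aldehyde (5S,6R)-6-formyl-2,6-dimethyl-5-(2-methylpent-4-en-2-yl)cyclohex-2-en-1-one F2, which cannot enolise at C10. Wittig methylenation with Ph3P=CH2 (from Ph3PCH3Br and KN(SiMe3)2, THF, −78 → 0 °C), selective for the aldehyde over the hindered conjugated ketone, returns 8.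

Step 2. The radical chain may be diverted by addition of the tertiary radical to the enone of a second molecule, or by thermal loss of HBr before propagation. The fallback sets out from 2 and comes back at 3 by a polar tert-alkylation instead of a radical one. The bromide is ionised with TiCl4 in CH2Cl2 at −78 °C in the presence of excess CH2=CHCH2SiMe3, and the allylsilane captures the tertiary cation (Sakurai-type SN1 allylation); the low temperature and excess silane are there to outrun a hydride shift from C5. This fallback makes no new compound (F0).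

Step 10. Magnesium insertion into the hindered bromide may be slow or incomplete, and attack at the gamma carbon of the allylic bromide (SN2′) would give the branched isomer. The fallback sets out from 14 and comes back at 17 through sulfone-anion alkylation. Displacement with PhSO2Na (DMF, 80 °C) gives drimenyl phenyl sulfone F3. Deprotonation with n-BuLi (THF, −78 °C) gives the lithio sulfone F4, which is not isolated and is alkylated with 15 to the coupled sulfone F5. Reductive desulfonylation with sodium amalgam Na(Hg) in Na2HPO4-buffered MeOH at −20 °C gives 17; the sulfone is not allylic, so no olefin should migrate.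

**Further compounds**

F1 | step 4 | (5S,6R)-6-(hydroxymethyl)-2,6-dimethyl-5-(2-methylpent-4-en-2-yl)cyclohex-2-en-1-one | O=C1C(C)=CC[C@@H](C(C)(C)CC=C)[C@@]1(CO)C
F2 | step 4 | (5S,6R)-6-formyl-2,6-dimethyl-5-(2-methylpent-4-en-2-yl)cyclohex-2-en-1-one | O=C1C(C)=CC[C@@H](C(C)(C)CC=C)[C@@]1(C=O)C
F0 | step 2 | none | none
F3 | step 10 | drimenyl phenyl sulfone, (1S,4aS,8aS)-2,5,5,8a-tetramethyl-1-[(phenylsulfonyl)methyl]-1,4,4a,5,6,7,8,8a-octahydronaphthalene | O=S(=O)(C[C@H]1C(C)=CC[C@H]2C(C)(C)CCC[C@]12C)c1ccccc1
F4 | step 10 | alpha-lithio derivative of drimenyl phenyl sulfone | [Li]C(S(=O)(=O)c1ccccc1)[C@H]1C(C)=CC[C@H]2C(C)(C)CCC[C@]12C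
F5 | step 10 | C11-(phenylsulfonyl) derivative of 17 (both C11 epimers) | CC(C)=CCC/C(C)=C/CC/C(C)=C/CC([C@H]1C(C)=CC[C@H]2C(C)(C)CCC[C@]12C)S(=O)(=O)c1ccccc1
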